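3100 turnovers per enzyme charged and per fraction of substrate left in alder and 3100 in elm: that is what we get from the target readings at 25.0 h, though elm had 5.56 times alder's enzyme.

| flask | substrate | enzyme | remark | time |
|---|---|---|---|---|
| alder | 0.075 M | 4.5 µM (in portions, 4) | run made earlier; portions every 4.0 h |  |
| elm | 0.075 M | 25 µM (in portions, 4) | run made earlier; portions every 4.0 h |  |
| grey | 0.075 M | 30 µM | everything together at the start | 100 h |
| green | 0.075 M | 7.5 µM (in portions, 4) | the portions of enzyme follow each other after 4.0 h, the first at the start | 25 h |

| run | time / h | target / % | substrate / % |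
|---|---|---|---|
| alder | 2.00 | 1.0 | 100.8 |
| alder | 5.00 | 1.5 | 97.5 |
| alder | 10.0 | 5.2 | 94.8 |
| alder | 25.0 | 15.7 | 83.1 |
| elm | 2.00 | 2.8 | 96.8 |
| elm | 5.00 | 9.6 | 90.2 |
| elm | 10.0 | 22.8 | 77.2 |
| elm | 25.0 | 50.8 | 50.3 |

(each reading ± 1 percentage point)

* the flask that ends with the higher amount of target, in percent of the substrate charged, or "neither" when 2 percentage points or less lies between them (grey / green / neither)
* final target, as a percentage of the substrate charged, in grey
* final target, as a percentage of the substrate charged, in green



With x the fraction of substrate S turned to target and E the whole enzyme charged, each count is S·x/E, divided by the fraction of substrate left. Their mean, 3100, is our turnover count N, the target formed per enzyme charged and per fraction of substrate left, a reading for 4 portions every 4.0 h, taken at 25 h.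

Green has that schedule and time, so target over substrate left should be N·E/S = 0.310, which makes x 23.7%. Grey has no count of its own, but the same reckoning on its 30 µM gives 55.4%. Grey's enzyme goes in at the start and grey runs 100 h against 25 h, so we read that figure as an estimate on the low side for grey, assuming target is not lost. So we expect grey to end higher, by about 32 percentage points or more on this estimate, a gap wider than the margin of 2 points.

The forecast names grey as the higher flask, with 72% in grey, from “Extrapolating the slowing curve”, and 23.5% in green.

The higher flask is grey, with 70.8% in grey and 24.6% in green, and green's own count comes to 3260 against our N of 3100.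

    substrate + enzyme → target + enzyme, rate k1*[substrate]^3*[enzyme]/(1 + ([substrate]/Kh1)^3) (0.0757 M, k = 1.03 × 10⁶ L³ mol⁻³ h⁻¹)
    enzyme ⇌ dormant form (K = 9.72, k = 0.0313 h⁻¹)
    enzyme → spent catalyst (k = 5.72 × 10⁻⁵ h⁻¹)

In green, the forward turning of enzyme into dormant form alone has a half-life of 22 h, a little shorter than the run of 25 h, while the turning into spent catalyst has 500 d. At 25.0 h green holds 56.9% of its catalyst as enzyme, 43.0% as dormant form (off-cycle) and 0.0814% as spent catalyst.

For a neighbouring flask, green with 3.0 × 10⁻⁶ M of enzyme, N gives target over substrate left of 0.124, so x is 11.0%. The computed flask ends at 11.4%, with 56.9% of its catalyst as enzyme, the same share as in green.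

The data are simulated with constants of no real substance; the scatter is artificial.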